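**Retrosynthetic overview**
1. The strategy rests on ring C: the vicinal pair C9 (quaternary; methyl and C8) and C18 (methine carrying C19), next to the C12–C17 fusion with ring D, is what an ester-enolate [3,3] shift onto a trisubstituted alkene delivers.
2. Ring B is cut last at C2=C3 (reductive coupling of a C2 methyl ketone with the ring A C3 ketone). Ring A is cut at C5=C6 (metathesis, then hydroboration for C5 and C6) and at C7–C8 (syn aldol on the C8 aldehyde).
3. Ring C is cut at C9–C18: Ireland–Claisen ring contraction of a ring-D-fused δ-lactone (O on C11, carbonyl C19) whose (E)-alkenyl group on C11 is axial, trans to the C12 methyl. C18 is formed epimeric and is corrected afterwards by aldehyde equilibration.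
4. The lactone is cut at C10–C11 into an (E)-alkenyllithium (from propargyl alcohol) and a ring D aldehyde ester from 3,3-dimethylcyclohexanone (C12 by auxiliary-controlled methylation, C18–C19 by cross-coupling, C17 by hydroxyl-directed hydrogenation).
5. Order of ring formation: D (starting material), C (step 12), A (step 26), B (step 31).

Key step: step 12

Remark on numbering: ring A is C3–C4–C5(OH)–C6(Me)–C7, ring B is C2(Me)=C3–C7–C8(OH)–C9(Me)–C18–C19–C20, ring C is C9–C10–C11–C12(Me)–C17–C18, ring D is C12–C13–C14–C15(Me)2–C16–C17; β is the face of the C12 methyl group.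
Assumption: the lithio-enamine methylation of step 3 is taken to give the (R)-keto ester under the toluene/HMPA protocol; if the sense is opposite, the toluene/THF protocol or the D-valine ester is used.
Assumption: (+)-Ipc2B(allyl), from (−)-α-pinene, is taken to give the (3R)-carbinol in step 24; this centre is later oxidised away.

Step 1
Reactants: 1 3,3-dimethylcyclohexanone; 2 dimethyl carbonate
Product: 3 methyl 4,4-dimethyl-2-oxocyclohexane-1-carboxylate
Conditions: NaH (2.2 equiv), THF, reflux; AcOH quench
Reagents that add atoms: none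
Why: Claisen-type C-acylation of the ketone enolate occurs at the α-carbon remote from the gem-dimethyl group (future C12) and is driven by formation of the stabilised β-keto ester enolate.

Step 2
Reactants: 3 methyl 4,4-dimethyl-2-oxocyclohexane-1-carboxylate; 4 L-valine tert-butyl ester
Product: 5 enamino ester (vinylogous carbamate of 3)
Conditions: BF3·OEt2 (cat.), benzene, reflux, Dean–Stark trap
Reagents that add atoms: none
Why: Condensation of the amine with the ketone gives the conjugated, hydrogen-bonded enamino ester that carries the chiral auxiliary for the alkylation.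

Step 3
Reactants: 5 enamino ester
Product: 7 methyl (1R)-1,4,4-trimethyl-2-oxocyclohexane-1-carboxylate, via N-alkyl ketimine 6 (not isolated)
Conditions: LiN(i-Pr)2, toluene, −78 °C; HMPA (1 equiv); MeI, −78 → −55 °C; then aq. AcOH/NaOAc, 23 °C
Reagents that add atoms: iodomethane, CI; water, O
Why: Asymmetric alkylation of the chelated lithio-enamine (chiral enamine alkylation of a β-keto ester): the valine ester chelate shields one face so that methyl iodide sets the quaternary C12 centre, and hydrolysis returns the ketone and the auxiliary.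

Step 4
Reactants: 7 methyl (1R)-1,4,4-trimethyl-2-oxocyclohexane-1-carboxylate
Product: 8 methyl (1R)-1,4,4-trimethyl-2-(trifluoromethanesulfonyloxy)cyclohex-2-ene-1-carboxylate
Conditions: KN(SiMe3)2, THF, −78 °C; PhNTf2, −78 → 0 °C; aq. NH4Cl
Reagents that add atoms: N-phenylbis(trifluoromethanesulfonimide), O=S(=O)(N(c1ccccc1)S(=O)(=O)C(F)(F)F)C(F)(F)F
Why: The ketone can enolise only toward C16 because C12 is quaternary, and O-sulfonylation of the potassium enolate gives the C17 enol triflate.

Step 5
Reactants: 8 enol triflate; 9 tert-butyl bromoacetate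
Product: 11 methyl (1R)-2-(2-tert-butoxy-2-oxoethyl)-1,4,4-trimethylcyclohex-2-ene-1-carboxylate, via Reformatsky reagent 10 (not isolated)
Conditions: 9, Zn dust (Me3SiCl-activated), THF, 40 °C; then 8, Pd2(dba)3 (2.5 mol%), XPhos (10 mol%), THF, 65 °C
Reagents that add atoms: none
Why: Negishi cross-coupling of the zinc ester enolate with the alkenyl triflate attaches C18–C19 at C17, the tert-butyl ester keeping the Reformatsky reagent from self-condensation.

Step 6
Reactants: 11 diester
Product: 12 tert-butyl 2-[(6R)-6-(hydroxymethyl)-3,3,6-trimethylcyclohex-1-en-1-yl]acetate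
Conditions: LiBH4, MeOH (1 equiv), Et2O, 0 → 23 °C; aq. NH4Cl
Reagents that add atoms: none
Why: LiBH4 reduces the methyl ester chemoselectively beside the far less electrophilic tert-butyl ester and gives the C11 carbinol needed as a directing group.

Step 7
Reactants: 12 homoallylic alcohol
Product: 13 tert-butyl 2-[(1S,2R)-2-(hydroxymethyl)-2,5,5-trimethylcyclohexyl]acetate
Conditions: H2 (1 atm), [Ir(cod)(PCy3)(py)]PF6 (5 mol%), CH2Cl2, 23 °C
Reagents that add atoms: none
Why: Hydroxyl-directed hydrogenation: the cationic iridium catalyst binds the homoallylic C11 hydroxyl and delivers hydrogen to the C16=C17 face cis to CH2OH, which sets C17 with H17 cis to C11 and the acetate arm cis to the C12 methyl.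

Step 8
Reactants: 13 saturated hydroxy ester
Product: 14 tert-butyl 2-[(1S,2R)-2-formyl-2,5,5-trimethylcyclohexyl]acetate
Conditions: Dess–Martin periodinane, NaHCO3, CH2Cl2, 23 °C
Reagents that add atoms: none
Why: Dess–Martin oxidation of the neopentyl primary alcohol gives the non-enolisable C11 aldehyde without touching the tert-butyl ester.

Step 9
Reactants: 15 propargyl alcohol
Product: 17 (E)-3-iodo-2-methylprop-2-en-1-ol, via alkenylalane 16 (not isolated)
Conditions: AlMe3 (3 equiv), Cp2ZrCl2 (25 mol%), CH2Cl2, 0 → 23 °C; then I2, THF, −30 → 0 °C; aq. K2CO3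
Reagents that add atoms: trimethylaluminium, C[Al](C)C; iodine, II
Why: Zirconium-catalysed syn-carboalumination of the terminal alkyne puts methyl on the internal carbon and aluminium on the terminus, and iodinolysis with retention gives the (E)-iodide.

Step 10
Reactants: 17 (E)-3-iodo-2-methylprop-2-en-1-ol
Product: 18 (E)-[(3-iodo-2-methylprop-2-enyl)oxymethyl]benzene
Conditions: NaH, BnBr, Bu4NI (cat.), THF, 0 → 23 °C
Reagents that add atoms: benzyl bromide, BrCc1ccccc1
Why: Williamson etherification protects the C8 hydroxyl as a benzyl ether that survives the organolithium, enolate and hydride steps and is removed in the hydrogenation of step 16.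

Step 11
Reactants: 18 (E)-alkenyl iodide; 14 ring D aldehyde ester
Product: 21 trans-fused δ-lactone bearing the axial (E)-alkenyl group on C11, via alkenyllithium 19 (not isolated), via lithium alkoxide 20 (not isolated)
Conditions: 18, t-BuLi (2.0 equiv), Et2O, −78 °C; 14, −78 °C; then 23 °C
Reagents that add atoms: none
Why: Iodine–lithium exchange with retention of the E geometry is followed by Felkin–Anh 1,2-addition to the α-quaternary aldehyde anti to the branched C12–C17 bond, which should set C11 with the alkenyl group trans to the C12 methyl, and the lithium alkoxide then closes the δ-lactone by acyl substitution at the tert-butyl ester.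

Step 12
Reactants: 21 trans-fused δ-lactone
Product: 24 octalin carboxylic acid with quaternary C9 (C19 axial on C18), via silyl ketene acetal 22 (not isolated), via trimethylsilyl ester 23 (not isolated)
Conditions: LiN(i-Pr)2 (1.3 equiv), Me3SiCl/Et3N (1:1, premixed), THF, −78 → 23 °C; solvent change to toluene, 110 °C; then 1 M HCl, THF, 23 °C
Reagents that add atoms: none
Why: Kinetic deprotonation at C18 and O-silylation give the cyclic silyl ketene acetal 22, whose C18=C19–O–C11–C10=C9 array undergoes a concerted suprafacial [3,3] shift through the boat-like bicyclo[2.2.2] transition state enforced by the C12–C17 tether; this is the Ireland–Claisen rearrangement of an alkenyl lactone, the known lactone-to-carbocycle ring contraction. Ring C closes by C9–C18 bonding across the lactone as C11–O breaks, a six-membered closure in which the allyl unit stays inside the new ring, so that C10=C11 becomes the cyclohexene double bond and C19 is released as the carboxyl group. C9 is controlled by the E geometry of C9=C10 together with the C11 configuration: bonding occurs on the alkene face syn to the departing oxygen, which puts the outside CH2OBn arm on the β face and the inside methyl, lying next to H17, on the α face. C18 is controlled by C11 alone: the axial alkenyl group reaches only the α face of the ketene acetal, so C19 emerges β, cis to the C12 methyl, and this centre is corrected by equilibration in step 14. The step needs O-silylation to outrun C-silylation and Claisen condensation (in situ Me3SiCl/Et3N quench at −78 °C) and it needs a reactive conformer, which the trans ring fusion supplies because the alkenyl group is already axial in the ground-state half-chair. The C11 epimer with an equatorial (Z)-alkenyl group would give C18 directly, but it must reach the boat by eclipsing the alkenyl group with the C12 methyl and pressing the inside substituent onto C16, so it is not used.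

Step 13
Reactants: 24 octalin carboxylic acid
Product: 25 primary alcohol (axial C19H2OH on C18)
Conditions: LiAlH4, THF, 0 → 65 °C; aq. NaOH work-up
Reagents that add atoms: none
Why: Hydride reduction of the hindered carboxylic acid gives the primary alcohol while the benzyl ether and the ring C alkene are inert.

Step 14
Reactants: 25 primary alcohol
Product: 27 equatorial C19 aldehyde (C18 as in the target), via axial aldehyde 26 (not isolated)
Conditions: Dess–Martin periodinane, NaHCO3, CH2Cl2, 23 °C; filtration; DBU (0.3 equiv), CH2Cl2, 23 °C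
Reagents that add atoms: none
Why: Oxidation gives the axial aldehyde, and base-catalysed enolisation then epimerises C18 under thermodynamic control to the equatorial aldehyde, which relieves the 1,3-diaxial contact with the C12 methyl and sets the C18 configuration of the target.

Step 15
Reactants: 27 equatorial C19 aldehyde
Product: 28 (E)-enone (C19=C20–C2(=O)–CH3)
Conditions: dimethyl (2-oxopropyl)phosphonate, LiCl, i-Pr2NEt, MeCN, 23 °C
Reagents that add atoms: dimethyl (2-oxopropyl)phosphonate, COP(=O)(OC)CC(C)=O
Why: Horner–Wadsworth–Emmons olefination under mild Masamune–Roush conditions adds C20, C2 and the C2 methyl as the (E)-enone without disturbing the now thermodynamic C18 centre.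

Step 16
Reactants: 28 (E)-enone
Product: 29 saturated keto alcohol (free C8 hydroxyl)
Conditions: H2 (4 atm), Pd(OH)2/C, EtOAc/EtOH, 23 °C
Reagents that add atoms: none
Why: One hydrogenation saturates the enone C19=C20 bond and the ring C alkene C10=C11 (no new stereocentre) and cleaves the benzyl ether by hydrogenolysis.

Step 17
Reactants: 29 keto alcohol
Product: 30 dioxolane alcohol
Conditions: ethane-1,2-diol, TsOH·H2O (cat.), benzene, reflux, Dean–Stark trap
Reagents that add atoms: ethane-1,2-diol, OCCO
Why: Acid-catalysed ketalisation masks the C2 ketone for the hydride, organoboron and borane steps that follow.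

Step 18
Reactants: 30 dioxolane alcohol
Product: 31 C8 aldehyde
Conditions: Dess–Martin periodinane, pyridine, CH2Cl2, 23 °C
Reagents that add atoms: none
Why: Buffered Dess–Martin oxidation of the neopentyl C8 alcohol gives the non-enolisable aldehyde and leaves the dioxolane intact.

Step 19
Reactants: 32 (R)-4-benzyloxazolidin-2-one; 33 3-methylbut-2-enoyl chloride
Product: 34 (R)-4-benzyl-3-(3-methylbut-2-enoyl)oxazolidin-2-one
Conditions: n-BuLi, THF, −78 °C; then 33, −78 → 0 °C
Reagents that add atoms: none
Why: N-Acylation of the lithiated oxazolidinone gives the imide that serves as the chiral C3–C7–C6 unit.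

Step 20
Reactants: 34 imide; 31 C8 aldehyde
Product: 36 syn-aldol adduct, via boron dienolate 35 (not isolated)
Conditions: 34, Bu2BOTf, Et3N, CH2Cl2, −78 → 0 °C; 31, −78 → 0 °C; then pH 7 buffer, MeOH, 30% H2O2, 0 °C
Reagents that add atoms: none
Why: Evans syn-aldol reaction of the boron dienolate at its α-carbon through a closed chair transition state, in which the (R)-benzyl auxiliary selects the enolate face and so sets C7 and C8 (7,8-syn, C8 hydroxyl as in the target) under reagent control, C7 carrying the isopropenyl group that becomes C6.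

Step 21
Reactants: 36 syn-aldol adduct
Product: 37 C8 tert-butyldimethylsilyl ether
Conditions: TBSOTf, 2,6-lutidine, CH2Cl2, 0 → 23 °C
Reagents that add atoms: tert-butyldimethylsilyl trifluoromethanesulfonate, CC(C)(C)[Si](C)(C)OS(=O)(=O)C(F)(F)F
Why: The reactive silyl triflate protects the hindered C8 hydroxyl and blocks retro-aldol cleavage in the later steps.

Step 22
Reactants: 37 silylated imide
Product: 38 C3 primary alcohol
Conditions: LiBH4, MeOH (1 equiv), THF, 0 °C; aq. NH4Cl
Reagents that add atoms: none
Why: Reductive cleavage of the N-acyloxazolidinone releases the primary alcohol and the recoverable auxiliary.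

Step 23
Reactants: 38 C3 primary alcohol
Product: 39 C3 aldehyde (α-isopropenyl)
Conditions: Dess–Martin periodinane, NaHCO3, CH2Cl2, 0 °C
Reagents that add atoms: none
Why: Buffered, non-basic oxidation gives the β,γ-unsaturated aldehyde without epimerisation at C7 or migration of the double bond into conjugation.

Step 24
Reactants: 39 C3 aldehyde
Product: 40 C3 homoallylic alcohol
Conditions: (+)-Ipc2B(allyl), Et2O, −78 °C; then 3 M NaOH, 30% H2O2
Reagents that add atoms: (+)-B-allyldiisopinocampheylborane, C=CCB([C@H]1C[C@H]2C[C@@H]([C@@H]1C)C2(C)C)[C@H]1C[C@H]2C[C@@H]([C@@H]1C)C2(C)C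
Why: Brown allylboration through a chair transition state adds C4 with the terminal alkene needed for ring closure, the reagent fixing the C3 carbinol (cis to C8 on the future ring), a centre that is oxidised away in step 30.

Step 25
Reactants: 40 C3 homoallylic alcohol
Product: 41 C3 triethylsilyl ether
Conditions: Et3SiCl, imidazole, DMF, 0 → 23 °C
Reagents that add atoms: chlorotriethylsilane, CC[Si](Cl)(CC)CC
Why: Silylation gives a triethylsilyl ether that can later be removed beside the two tert-butyldimethylsilyl ethers.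

Step 26
Reactants: 41 diene
Product: 42 cyclopentene (ring A closed, C5=C6)
Conditions: second-generation Grubbs catalyst (5 mol%), CH2Cl2, 40 °C
Reagents that add atoms: none
Why: Ring-closing metathesis of the allyl and isopropenyl groups closes the five-membered ring A as the trisubstituted alkene C5=C6 with loss of ethene.

Step 27
Reactants: 42 cyclopentene
Product: 44 C5 alcohol, via alkylborane 43 (not isolated)
Conditions: BH3·THF, THF, 0 → 23 °C; then 3 M NaOH, 30% H2O2, 0 → 23 °C
Reagents that add atoms: hydrogen peroxide, OO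
Why: Hydroboration–oxidation adds B–H syn across C5=C6 from the face opposite the C7 side chain with boron on the less substituted C5, so that after oxidation with retention the C5 hydroxyl is trans to the C6 methyl and the C6 methyl is cis to C8.

Step 28
Reactants: 44 C5 alcohol
Product: 45 C5,C8-bis(tert-butyldimethylsilyl) C3-triethylsilyl ether
Conditions: TBSCl, imidazole, DMF, 40 °C
Reagents that add atoms: tert-butyl(chloro)dimethylsilane, CC(C)(C)[Si](C)(C)Cl
Why: Silylation of the secondary cyclopentanol protects C5–OH through the oxidation and the reductive coupling.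

Step 29
Reactants: 45 fully protected intermediate
Product: 46 C3 alcohol with free C2 ketone
Conditions: PPTS, acetone/H2O (10:1), 55 °C
Reagents that add atoms: water, O
Why: Mild acid hydrolysis removes the dioxolane and the secondary triethylsilyl ether in one operation while both tert-butyldimethylsilyl ethers remain.

Step 30
Reactants: 46 hydroxy ketone
Product: 47 C2,C3-diketone
Conditions: Dess–Martin periodinane, NaHCO3, CH2Cl2, 0 → 23 °C
Reagents that add atoms: none
Why: Neutral Dess–Martin oxidation gives the ring A ketone at C3 without epimerising the adjacent C7 centre or eliminating the β-silyloxy groups.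

Step 31
Reactants: 47 diketone
Product: 48 bis(tert-butyldimethylsilyl) ether of the target
Conditions: TiCl3(DME)1.5, Zn–Cu couple, DME, reflux; 47 added slowly by syringe pump (high dilution)
Reagents that add atoms: none
Why: Intramolecular McMurry coupling: low-valent titanium joins the two ketones to a titanium pinacolate and deoxygenates it to the tetrasubstituted C2=C3 alkene, closing the eight-membered ring B, whose size fixes the alkene geometry (C20 cis to C7).

Step 32
Reactants: 48 bis-silyl ether
Product: 49 CNP0213887.1 (target)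
Conditions: HF·pyridine, pyridine, THF, 0 → 40 °C
Reagents that add atoms: none
Why: Buffered fluoride cleavage removes both silyl ethers without acid-induced migration of the tetrasubstituted alkene.

**Compound list**
1 | 3,3-dimethylcyclohexanone | CC1(C)CCCC(=O)C1 | starting material
2 | dimethyl carbonate | COC(=O)OC | starting material
3 | methyl 4,4-dimethyl-2-oxocyclohexane-1-carboxylate (racemic) | COC(=O)C1CCC(C)(C)CC1=O | intermediate
4 | L-valine tert-butyl ester | CC(C)[C@H](N)C(=O)OC(C)(C)C | starting material
5 | methyl 2-{[(2S)-1-tert-butoxy-3-methyl-1-oxobutan-2-yl]amino}-4,4-dimethylcyclohex-1-ene-1-carboxylate (enamino ester) | COC(=O)C1=C(N[C@@H](C(C)C)C(=O)OC(C)(C)C)CC(C)(C)CC1 | intermediate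
6 | N-alkyl ketimine of 7 (C12 methylated, not isolated) | COC(=O)[C@]1(C)CCC(C)(C)CC1=N[C@@H](C(C)C)C(=O)OC(C)(C)C | intermediate
7 | methyl (1R)-1,4,4-trimethyl-2-oxocyclohexane-1-carboxylate | COC(=O)[C@]1(C)CCC(C)(C)CC1=O | intermediate
8 | methyl (1R)-1,4,4-trimethyl-2-(trifluoromethanesulfonyloxy)cyclohex-2-ene-1-carboxylate | COC(=O)[C@]1(C)CCC(C)(C)C=C1OS(=O)(=O)C(F)(F)F | intermediate
9 | tert-butyl bromoacetate | BrCC(=O)OC(C)(C)C | starting material
10 | (2-tert-butoxy-2-oxoethyl)zinc bromide (not isolated) | Br[Zn]CC(=O)OC(C)(C)C | intermediate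
11 | methyl (1R)-2-(2-tert-butoxy-2-oxoethyl)-1,4,4-trimethylcyclohex-2-ene-1-carboxylate | COC(=O)[C@]1(C)CCC(C)(C)C=C1CC(=O)OC(C)(C)C | intermediate
12 | tert-butyl 2-[(6R)-6-(hydroxymethyl)-3,3,6-trimethylcyclohex-1-en-1-yl]acetate | OC[C@]1(C)CCC(C)(C)C=C1CC(=O)OC(C)(C)C | intermediate
13 | tert-butyl 2-[(1S,2R)-2-(hydroxymethyl)-2,5,5-trimethylcyclohexyl]acetate | OC[C@]1(C)CCC(C)(C)C[C@H]1CC(=O)OC(C)(C)C | intermediate
14 | tert-butyl 2-[(1S,2R)-2-formyl-2,5,5-trimethylcyclohexyl]acetate | O=C[C@]1(C)CCC(C)(C)C[C@H]1CC(=O)OC(C)(C)C | intermediate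
15 | propargyl alcohol | C#CCO | starting material
16 | (E)-alkenylalane, dimethylaluminium alkoxide form (not isolated) | C[Al](C)OC/C(C)=C/[Al](C)C | intermediate
17 | (E)-3-iodo-2-methylprop-2-en-1-ol | OC/C(C)=C/I | intermediate
18 | (E)-[(3-iodo-2-methylprop-2-enyl)oxymethyl]benzene | I/C=C(C)/COCc1ccccc1 | intermediate
19 | (E)-3-benzyloxy-2-methylprop-1-enyllithium (not isolated) | [Li]/C=C(C)/COCc1ccccc1 | intermediate
20 | lithium alkoxide of the C11 carbinol, tert-butyl ester (not isolated) | [Li+].[O-][C@H](/C=C(C)/COCc1ccccc1)[C@]1(C)CCC(C)(C)C[C@H]1CC(=O)OC(C)(C)C | intermediate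
21 | trans-fused δ-lactone (O on C11, carbonyl C19); (E)-3-benzyloxy-2-methylprop-1-enyl group on C11 axial, trans to the C12 methyl | c1ccccc1COC/C(C)=C/[C@H]2OC(=O)C[C@@H]3CC(C)(C)CC[C@@]23C | intermediate
22 | trimethylsilyl ketene acetal of 21 (not isolated) | c1ccccc1COC/C(C)=C/[C@H]2OC(O[Si](C)(C)C)=C[C@@H]3CC(C)(C)CC[C@@]23C | intermediate
23 | trimethylsilyl ester of 24 (not isolated) | c1ccccc1COC[C@@]2(C)C=C[C@]3(C)CCC(C)(C)C[C@H]3[C@H]2C(=O)O[Si](C)(C)C | intermediate
24 | octalin carboxylic acid: C9 quaternary (α methyl, β CH2OBn), C10=C11, C19OOH on C18 β (axial, cis to C12 methyl) | c1ccccc1COC[C@@]2(C)C=C[C@]3(C)CCC(C)(C)C[C@H]3[C@H]2C(=O)O | intermediate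
25 | primary alcohol from 24 (axial C19H2OH) | c1ccccc1COC[C@@]2(C)C=C[C@]3(C)CCC(C)(C)C[C@H]3[C@H]2CO | intermediate
26 | axial C19 aldehyde (not isolated) | c1ccccc1COC[C@@]2(C)C=C[C@]3(C)CCC(C)(C)C[C@H]3[C@H]2C=O | intermediate
27 | equatorial C19 aldehyde (C18 as in the target) | c1ccccc1COC[C@@]2(C)C=C[C@]3(C)CCC(C)(C)C[C@H]3[C@@H]2C=O | intermediate
28 | (E)-enone, C18–CH=CH–C(=O)CH3 | c1ccccc1COC[C@@]2(C)C=C[C@]3(C)CCC(C)(C)C[C@H]3[C@@H]2/C=C/C(C)=O | intermediate
29 | saturated keto alcohol (C8–OH, C2 ketone, trans-decalin) | OC[C@@]1(C)CC[C@]2(C)CCC(C)(C)C[C@H]2[C@@H]1CCC(C)=O | intermediate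
30 | dioxolane alcohol | OC[C@@]1(C)CC[C@]2(C)CCC(C)(C)C[C@H]2[C@@H]1CCC1(C)OCCO1 | intermediate
31 | C8 aldehyde | O=C[C@@]1(C)CC[C@]2(C)CCC(C)(C)C[C@H]2[C@@H]1CCC1(C)OCCO1 | intermediate
32 | (R)-4-benzyloxazolidin-2-one | O=C1N[C@H](Cc2ccccc2)CO1 | starting material
33 | 3-methylbut-2-enoyl chloride | CC(C)=CC(Cl)=O | starting material
34 | (R)-4-benzyl-3-(3-methylbut-2-enoyl)oxazolidin-2-one | CC(C)=CC(=O)N1[C@H](Cc2ccccc2)COC1=O | intermediate
35 | dibutylboron (Z)-dienolate of 34 (not isolated) | CCCCB(CCCC)O/C(=C\C(C)=C)N1[C@H](Cc2ccccc2)COC1=O | intermediate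
36 | syn-aldol adduct (imide at C3, isopropenyl on C7, C8–OH) | O=C(N1[C@H](Cc2ccccc2)COC1=O)[C@H](C(C)=C)[C@@H](O)[C@@]1(C)CC[C@]2(C)CCC(C)(C)C[C@H]2[C@@H]1CCC1(C)OCCO1 | intermediate
37 | C8 tert-butyldimethylsilyl ether of 36 | O=C(N1[C@H](Cc2ccccc2)COC1=O)[C@H](C(C)=C)[C@@H](O[Si](C)(C)C(C)(C)C)[C@@]1(C)CC[C@]2(C)CCC(C)(C)C[C@H]2[C@@H]1CCC1(C)OCCO1 | intermediate
38 | C3 primary alcohol | OC[C@H](C(C)=C)[C@@H](O[Si](C)(C)C(C)(C)C)[C@@]1(C)CC[C@]2(C)CCC(C)(C)C[C@H]2[C@@H]1CCC1(C)OCCO1 | intermediate
39 | C3 aldehyde | O=C[C@H](C(C)=C)[C@@H](O[Si](C)(C)C(C)(C)C)[C@@]1(C)CC[C@]2(C)CCC(C)(C)C[C@H]2[C@@H]1CCC1(C)OCCO1 | intermediate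
40 | (3R)-homoallylic alcohol | C=CC[C@@H](O)[C@H](C(C)=C)[C@@H](O[Si](C)(C)C(C)(C)C)[C@@]1(C)CC[C@]2(C)CCC(C)(C)C[C@H]2[C@@H]1CCC1(C)OCCO1 | intermediate
41 | C3 triethylsilyl ether of 40 | C=CC[C@@H](O[Si](CC)(CC)CC)[C@H](C(C)=C)[C@@H](O[Si](C)(C)C(C)(C)C)[C@@]1(C)CC[C@]2(C)CCC(C)(C)C[C@H]2[C@@H]1CCC1(C)OCCO1 | intermediate
42 | cyclopentene (ring A, C5=C6; C3–OSiEt3 cis to C8) | CC[Si](CC)(CC)O[C@@H]1CC=C(C)[C@@H]1[C@@H](O[Si](C)(C)C(C)(C)C)[C@@]1(C)CC[C@]2(C)CCC(C)(C)C[C@H]2[C@@H]1CCC1(C)OCCO1 | intermediate
43 | C5 alkylborane (not isolated) | CC[Si](CC)(CC)O[C@@H]1C[C@@H](B)[C@H](C)[C@@H]1[C@@H](O[Si](C)(C)C(C)(C)C)[C@@]1(C)CC[C@]2(C)CCC(C)(C)C[C@H]2[C@@H]1CCC1(C)OCCO1 | intermediate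
44 | C5 alcohol (C5–OH trans to C6 methyl; C6 methyl cis to C8) | CC[Si](CC)(CC)O[C@@H]1C[C@@H](O)[C@H](C)[C@@H]1[C@@H](O[Si](C)(C)C(C)(C)C)[C@@]1(C)CC[C@]2(C)CCC(C)(C)C[C@H]2[C@@H]1CCC1(C)OCCO1 | intermediate
45 | C5,C8-bis(tert-butyldimethylsilyl) C3-triethylsilyl ether | CC[Si](CC)(CC)O[C@@H]1C[C@@H](O[Si](C)(C)C(C)(C)C)[C@H](C)[C@@H]1[C@@H](O[Si](C)(C)C(C)(C)C)[C@@]1(C)CC[C@]2(C)CCC(C)(C)C[C@H]2[C@@H]1CCC1(C)OCCO1 | intermediate
46 | C3 alcohol with free C2 ketone | O[C@@H]1C[C@@H](O[Si](C)(C)C(C)(C)C)[C@H](C)[C@@H]1[C@@H](O[Si](C)(C)C(C)(C)C)[C@@]1(C)CC[C@]2(C)CCC(C)(C)C[C@H]2[C@@H]1CCC(C)=O | intermediate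
47 | C2,C3-diketone | O=C1C[C@@H](O[Si](C)(C)C(C)(C)C)[C@H](C)[C@@H]1[C@@H](O[Si](C)(C)C(C)(C)C)[C@@]1(C)CC[C@]2(C)CCC(C)(C)C[C@H]2[C@@H]1CCC(C)=O | intermediate
48 | C5,C8-bis(tert-butyldimethylsilyl) ether of the target | C/C1=C2\C[C@@H](O[Si](C)(C)C(C)(C)C)[C@H](C)[C@@H]2[C@@H](O[Si](C)(C)C(C)(C)C)[C@@]2(C)CC[C@]3(C)CCC(C)(C)C[C@H]3[C@@H]2CC1 | intermediate
49 | CNP0213887.1, (5R,6R,7S,8R,9S,12S,17S,18S) in the numbering used here | C/C1=C2\C[C@@H](O)[C@H](C)[C@@H]2[C@@H](O)[C@@]2(C)CC[C@]3(C)CCC(C)(C)C[C@H]3[C@@H]2CC1 | target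

**Step count**
Total: 32 steps. Longest linear sequence: 29 steps (steps 1–8, 11–18, 20–32); steps 9–10 and step 19 make the two side fragments.

**Steps most likely to fail**

Step 31. The reductive coupling may stall at the titanium pinacolate or turn intermolecular, and long exposure of the α-branched cyclopentanone to Lewis-acidic titanium may epimerise C7 or eliminate the β-silyloxy groups. The fallback sets out from 47 and comes back at 48: SmI2 (THF, HMPA, −78 → 0 °C) effects the ketyl–ketone pinacol cyclisation to the ring B cis-2,3-diol F1; thiocarbonyldiimidazole (DMAP, toluene, reflux) converts it into the cyclic thiocarbonate F2; 1,3-dimethyl-2-phenyl-1,3,2-diazaphospholidine (40 °C) then carries out the Corey–Winter olefination, a stereospecific syn elimination that gives 48.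

Step 12. The [3,3] shift may be slow because the boat transition state is strained by the trans ring fusion and by allylic strain at the terminus that becomes quaternary, which gives the ketene acetal time for C-silylation, hydrolysis or elimination.

Step 11. The addition may show poor facial selectivity at the α-quaternary aldehyde, the organolithium may attack the ester, or lactonisation may stay incomplete. The fallback sets out from 14 and 18 and comes back at 21: the adduct of 19 and 14 is quenched at −78 °C to keep the hydroxy ester F3 as both C11 epimers; Dess–Martin oxidation gives the enone F4; Corey–Bakshi–Shibata reduction ((S)-2-methyl-CBS-oxazaborolidine, catecholborane, toluene, −78 °C), with the tertiary C12 as the large group, gives the single C11 epimer F5 under reagent control; NaH (cat.) in THF closes the lactone 21.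

Further compounds
F1 | step 31 | ring B cis-2,3-diol from pinacol cyclisation of 47 (bis-silyl ether; C2 and C3 not defined) | CC1(O)C2(O)C[C@@H](O[Si](C)(C)C(C)(C)C)[C@H](C)[C@@H]2[C@@H](O[Si](C)(C)C(C)(C)C)[C@@]2(C)CC[C@]3(C)CCC(C)(C)C[C@H]3[C@@H]2CC1
F2 | step 31 | cyclic 2,3-thiocarbonate of F1 | CC12OC(=S)OC1(C[C@@H](O[Si](C)(C)C(C)(C)C)[C@@H]3C)[C@H]3[C@@H](O[Si](C)(C)C(C)(C)C)[C@@]1(C)CC[C@]3(C)CCC(C)(C)C[C@H]3[C@@H]1CC2
F3 | step 11 | hydroxy tert-butyl ester, both C11 epimers | OC(/C=C(C)/COCc1ccccc1)[C@]1(C)CCC(C)(C)C[C@H]1CC(=O)OC(C)(C)C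
F4 | step 11 | C11 enone | O=C(/C=C(C)/COCc1ccccc1)[C@]1(C)CCC(C)(C)C[C@H]1CC(=O)OC(C)(C)C
F5 | step 11 | hydroxy tert-butyl ester, single C11 epimer (configuration as in 20) | O[C@H](/C=C(C)/COCc1ccccc1)[C@]1(C)CCC(C)(C)C[C@H]1CC(=O)OC(C)(C)C
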